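**Assumption:** germacrane numbering with the lactone closed to O‑6 (ester on C8, epoxide C1/C10, ketone C3, CH2OH = C15). The C3 carbinol of 8–22 is an epimer mixture (it ends as the ketone), and the acetal/lactol carbon C6 of 3–19 is an anomer mixture.

**Retrosynthetic overview**
1. Target 23 ⇐ diol‑lactone 21 by one dioxirane operation: epoxidation of the Z‑Δ1(10) olefin and oxidation of C3–OH, so the sensitive β‑hydroxy/β,γ‑epoxy ketone appears only at the end.
2. 21 ⇐ lactol 19 by closing C6–C7, the bond the germacrene cyclase makes, with Cr(II) on the unprotected lactol that already carries the C8 ester; the γ‑lactone closes in the same operation.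
3. 19 ⇐ vinyl epoxide 15 (bromide opening with in‑situ acylation) ⇐ aldehyde 11 (enamine α‑chlorination, vinylalumination; the oxygen moves from C7 to C8).
4. 11 ⇐ nerol (Z‑olefin, C1, C2, C7–C10, C14) + aldehyde 4 (C3–C6, C15; C4 set by organocatalytic hydroxymethylation), joined by α‑selective allylbarium addition.
5. Ring order: ten‑membered carbocycle → γ‑lactone (same step) → epoxide.

**Step 1**
Reactants: 1 4,4-dimethoxybutanal; 2 formaldehyde (37% aq.)
Product: 4 (3S)-5-methoxyoxolane-3-carbaldehyde, via aldol adduct 3 (not isolated)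
Conditions: (R)-α,α-diphenylprolinol TMS ether (10 mol%), pH 7 phosphate buffer, toluene, rt; extract; PPTS (5 mol%), 4 Å MS, CH2Cl2, 0 °C → rt; used at once
Reagents that add atoms: none
Why: Enamine (Jørgensen–Hayashi) cross‑aldol with formaldehyde, in which the (R)‑catalyst shields one enamine face so that CH2OH enters to give the 2S centre (= C4), followed by acid‑catalysed closure of the γ‑hydroxy acetal to the methyl lactol ether, which ties C15–OH and C6 into one ring.

**Step 2**
Reactants: 5 nerol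
Product: 6 neryl chloride
Conditions: NCS, Me2S, CH2Cl2, −40 → 0 °C
Reagents that add atoms: N-chlorosuccinimide O=C1CCC(=O)N1Cl
Why: Corey–Kim chlorination displaces the alkoxysulfonium group by SN2 without allylic transposition or loss of the Z geometry.

**Step 3**
Reactants: 6 neryl chloride; 4 (3S)-5-methoxyoxolane-3-carbaldehyde
Product: 9 triethylsilyl ether of (3Z)-1-[(3S)-5-methoxyoxolan-3-yl]-4,8-dimethylnona-3,7-dien-1-ol, via neryl barium chloride 7 (not isolated), via barium alkoxide 8 (not isolated)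
Conditions: BaI2, lithium biphenylide (2 equiv), THF, rt; 6, −78 °C; 4, −78 °C; then Et3SiCl, −78 → 0 °C
Reagents that add atoms: chlorotriethylsilane CC[Si](Cl)(CC)CC
Why: Yamamoto allylbarium addition, which attacks aldehydes at the α‑carbon with retention of the Z geometry at −78 °C, with silylation of the alkoxide in the same flask; the new C3 carbinol forms unselectively, which does not matter.

**Step 4**
Reactants: 9 triethylsilyl ether from step 3
Product: 11 (4Z)-7-[(3S)-5-methoxyoxolan-3-yl]-4-methyl-7-[(triethylsilyl)oxy]hept-4-enal, via terminal diol 10 (not isolated)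
Conditions: K2OsO2(OH)4 (1 mol%), (DHQD)2PHAL (5 mol%), NMO (1.1 equiv), acetone/H2O, 0 °C; then NaIO4, pH 7 buffer, 0 °C → rt
Reagents that add atoms: N-methylmorpholine N-oxide C[N+]1([O-])CCOCC1; water O
Why: Ligand‑accelerated OsO4 dihydroxylation (Sharpless ligand, Upjohn reoxidant) prefers the unhindered isopropylidene terminus over the Z‑trisubstituted internal olefin, and periodate glycol cleavage then gives the aldehyde under neutral conditions that spare the TES ether and the acetal.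

**Step 5**
Reactants: 11 aldehyde from step 4
Product: 12 (2S,4Z)-2-chloro-7-[(3S)-5-methoxyoxolan-3-yl]-4-methyl-7-[(triethylsilyl)oxy]hept-4-enal
Conditions: NCS (1.2 equiv), (2R,5R)-2,5-diphenylpyrrolidine (10 mol%), CH2Cl2, 0 °C → rt; used crude
Reagents that add atoms: N-chlorosuccinimide O=C1CCC(=O)N1Cl
Why: Jørgensen enamine α‑chlorination, where the C2‑symmetric (2R,5R)‑amine shields one enamine face to give the 2S chloride at C8, a centre that is deliberately inverted in step 6.

**Step 6**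
Reactants: 12 α-chloro aldehyde; 13 methyl propiolate
Product: 15 methyl 2-{(2R,3R)-3-[(2Z)-5-[(3S)-5-methoxyoxolan-3-yl]-2-methyl-5-[(triethylsilyl)oxy]pent-2-en-1-yl]oxiran-2-yl}prop-2-enoate, via chlorohydrin 14 (not isolated)
Conditions: DIBAL-H, NMO, THF, 0 °C; 13, 0 °C; then 12, 0 °C → rt; Rochelle salt work-up; crude 14: Cs2CO3, MeCN, rt
Reagents that add atoms: none
Why: Ramachandran vinylalumination (α‑aluminoacrylate from 1,4‑hydroalumination of the propiolate) adds to the α‑chloro aldehyde (Cornforth/Felkin, anti) without amine base, and carbonate then closes the epoxide by SN2 with inversion at C8, which places the oxygen on C8 as 8R; the minor cis‑epoxide converges in step 9.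

**Step 7**
Reactants: 15 vinyl epoxide; 16 (2R)-2-methylbutanoic acid
Product: 18 methyl (2Z,4R,6Z)-2-(bromomethyl)-9-[(3S)-5-methoxyoxolan-3-yl]-6-methyl-4-{[(2R)-2-methylbutanoyl]oxy}-9-[(triethylsilyl)oxy]nona-2,6-dienoate, via lithium alkoxide 17 (not isolated)
Conditions: 16 (2.4 equiv), DCC (1.2 equiv), CH2Cl2, 0 °C → rt (anhydride formed in the flask); add to 15, LiBr (3 equiv), THF, 0 °C → rt; aq. NH4Cl
Reagents that add atoms: lithium bromide [Li+].[Br-]
Why: Halide‑mediated acylative opening of the acrylate‑activated vinyl epoxide: bromide attacks C13 (SN2′; any SN2 isomer at C7 gives the same allylmetal later) with retention at C8, and the lithium alkoxide is acylated at once by the anhydride, so no free hydroxy ester that could migrate the acyl group or form a butenolide is ever present.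

**Step 8**
Reactants: 18 bromo ester
Product: 19 methyl (2Z,4R,6Z)-2-(bromomethyl)-9-hydroxy-9-[(3S)-5-hydroxyoxolan-3-yl]-6-methyl-4-{[(2R)-2-methylbutanoyl]oxy}nona-2,6-dienoate
Conditions: 0.2 M aq. HCl/THF (1:4), 0 °C → rt
Reagents that add atoms: water O
Why: Dilute acid hydrolyses the methyl lactol ether and the labile TES ether while the esters and the allylic bromide survive; no stereocentre is α to a carbonyl, so none can epimerise.

**Step 9**
Reactants: 19 lactol bromide
Product: 21 (4S,6R,7S,8R)-3,15-dihydroxy-8-[(2R)-2-methylbutanoyloxy]germacra-1(10)Z,11(13)-dien-12,6-olide, via hydroxy ester 20 (not isolated)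
Conditions: CrCl2 (10 equiv), THF/DMF 10:1, syringe-pump addition of 19 over 12 h (final 2 mM), rt; 1 M HCl work-up; CSA (cat.), CH2Cl2, rt
Reagents that add atoms: none
Why: Proposed new method: Cr(II) turns the allylic bromide into an equilibrating 2‑(methoxycarbonyl)allylchromium(III) that adds through C7 to the aldehyde released from the lactol (Cr(III) acts as Lewis acid on the ring–chain equilibrium) in a chair Zimmerman–Traxler transition state with both tether ends equatorial (6,7‑anti, hence the trans‑lactone) and anti to the C8–C9 bond with H‑8 inside (A1,3 strain), giving 6R,7S, after which the chromium alkoxide lactonises onto the methyl ester; the closest known chemistry is the Nozaki–Hiyama–Kishi macrocyclisation of 2‑(bromomethyl)alkenoate aldehydes to ten‑membered germacranolides and Barbier allylation of unprotected lactols.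

**Step 10**
Reactants: 21 diol-lactone
Product: 23 (1R,4S,6R,7S,8R,10S)-1,10-epoxy-15-hydroxy-8-[(2R)-2-methylbutanoyloxy]-3-oxogermacr-11(13)-en-12,6-olide (CNP0219035.1), via epoxy diol 22 (not isolated)
Conditions: DMDO (ca. 0.07 M in acetone, 3–4 equiv), CH2Cl2, −20 °C (epoxidation) → rt (alcohol oxidation), monitored; evaporate
Reagents that add atoms: dimethyldioxirane CC1(C)OO1
Why: Dioxirane oxidation first epoxidises the electron‑rich trisubstituted olefin (syn addition to the Z‑olefin gives the cis‑epoxide; attack is expected on the exposed outer β‑face, 1R,10S, but this is not proven) and then oxidises the secondary hydroxyl of the 1,3‑diol faster than the primary one to the β‑hydroxy ketone, under neutral conditions that the β,γ‑epoxy ketone and the electron‑poor methylene lactone tolerate.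

**Compound list**
1 | 4,4-dimethoxybutanal | O=CCCC(OC)OC | starting material
2 | formaldehyde | C=O | starting material
3 | (2S)-2-(hydroxymethyl)-4,4-dimethoxybutanal | O=C[C@H](CO)CC(OC)OC | intermediate (not isolated)
4 | (3S)-5-methoxyoxolane-3-carbaldehyde | O=C[C@@H]1COC(OC)C1 | intermediate
5 | nerol | CC(C)=CCC/C(C)=C\CO | starting material
6 | neryl chloride | CC(C)=CCC/C(C)=C\CCl | intermediate
7 | neryl barium chloride | CC(C)=CCC/C(C)=C\C[Ba]Cl | intermediate (not isolated)
8 | chlorobarium (3Z)-1-[(3S)-5-methoxyoxolan-3-yl]-4,8-dimethylnona-3,7-dien-1-olate | CC(C)=CCC/C(C)=C\CC(O[Ba]Cl)[C@@H]1COC(OC)C1 | intermediate (not isolated)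
9 | triethylsilyl ether of (3Z)-1-[(3S)-5-methoxyoxolan-3-yl]-4,8-dimethylnona-3,7-dien-1-ol | CC(C)=CCC/C(C)=C\CC(O[Si](CC)(CC)CC)[C@@H]1COC(OC)C1 | intermediate
10 | (6Z)-9-[(3S)-5-methoxyoxolan-3-yl]-2,6-dimethyl-9-[(triethylsilyl)oxy]non-6-ene-2,3-diol | CC(C)(O)C(O)CC/C(C)=C\CC(O[Si](CC)(CC)CC)[C@@H]1COC(OC)C1 | intermediate (not isolated)
11 | (4Z)-7-[(3S)-5-methoxyoxolan-3-yl]-4-methyl-7-[(triethylsilyl)oxy]hept-4-enal | O=CCC/C(C)=C\CC(O[Si](CC)(CC)CC)[C@@H]1COC(OC)C1 | intermediate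
12 | (2S,4Z)-2-chloro-7-[(3S)-5-methoxyoxolan-3-yl]-4-methyl-7-[(triethylsilyl)oxy]hept-4-enal | O=C[C@@H](Cl)C/C(C)=C\CC(O[Si](CC)(CC)CC)[C@@H]1COC(OC)C1 | intermediate
13 | methyl propiolate | C#CC(=O)OC | starting material
14 | methyl (3R,4S,6Z)-4-chloro-3-hydroxy-9-[(3S)-5-methoxyoxolan-3-yl]-6-methyl-2-methylidene-9-[(triethylsilyl)oxy]non-6-enoate | C=C(C(=O)OC)[C@@H](O)[C@@H](Cl)C/C(C)=C\CC(O[Si](CC)(CC)CC)[C@@H]1COC(OC)C1 | intermediate (not isolated)
15 | methyl 2-{(2R,3R)-3-[(2Z)-5-[(3S)-5-methoxyoxolan-3-yl]-2-methyl-5-[(triethylsilyl)oxy]pent-2-en-1-yl]oxiran-2-yl}prop-2-enoate | C=C(C(=O)OC)[C@H]1O[C@@H]1C/C(C)=C\CC(O[Si](CC)(CC)CC)[C@@H]2COC(OC)C2 | intermediate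
16 | (2R)-2-methylbutanoic acid | CC[C@@H](C)C(=O)O | starting material
17 | lithium alkoxide of methyl (2Z,4R,6Z)-2-(bromomethyl)-4-hydroxy-9-[(3S)-5-methoxyoxolan-3-yl]-6-methyl-9-[(triethylsilyl)oxy]nona-2,6-dienoate | BrC/C(C(=O)OC)=C\[C@H]([O-])C/C(C)=C\CC(O[Si](CC)(CC)CC)[C@@H]1COC(OC)C1.[Li+] | intermediate (not isolated)
18 | methyl (2Z,4R,6Z)-2-(bromomethyl)-9-[(3S)-5-methoxyoxolan-3-yl]-6-methyl-4-{[(2R)-2-methylbutanoyl]oxy}-9-[(triethylsilyl)oxy]nona-2,6-dienoate | BrC/C(C(=O)OC)=C\[C@H](OC(=O)[C@H](C)CC)C/C(C)=C\CC(O[Si](CC)(CC)CC)[C@@H]1COC(OC)C1 | intermediate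
19 | methyl (2Z,4R,6Z)-2-(bromomethyl)-9-hydroxy-9-[(3S)-5-hydroxyoxolan-3-yl]-6-methyl-4-{[(2R)-2-methylbutanoyl]oxy}nona-2,6-dienoate | BrC/C(C(=O)OC)=C\[C@H](OC(=O)[C@H](C)CC)C/C(C)=C\CC(O)[C@@H]1COC(O)C1 | intermediate
20 | methyl (4S,6R,7S,8R)-3,6,15-trihydroxy-8-[(2R)-2-methylbutanoyloxy]germacra-1(10)Z,11(13)-dien-12-oate (formed as its chromium alkoxide) | C=C(C(=O)OC)[C@H]1[C@H](O)C[C@@H](CO)C(O)C/C=C(C)\C[C@H]1OC(=O)[C@H](C)CC | intermediate (not isolated)
21 | (4S,6R,7S,8R)-3,15-dihydroxy-8-[(2R)-2-methylbutanoyloxy]germacra-1(10)Z,11(13)-dien-12,6-olide | C=C1C(=O)O[C@@H]2C[C@@H](CO)C(O)C/C=C(C)\C[C@@H](OC(=O)[C@H](C)CC)[C@@H]12 | intermediate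
22 | (1R,4S,6R,7S,8R,10S)-1,10-epoxy-3,15-dihydroxy-8-[(2R)-2-methylbutanoyloxy]germacr-11(13)-en-12,6-olide | C=C1C(=O)O[C@@H]2C[C@@H](CO)C(O)C[C@H]3O[C@@]3(C)C[C@@H](OC(=O)[C@H](C)CC)[C@@H]12 | intermediate (not isolated)
23 | (1R,4S,6R,7S,8R,10S)-1,10-epoxy-15-hydroxy-8-[(2R)-2-methylbutanoyloxy]-3-oxogermacr-11(13)-en-12,6-olide | C=C1C(=O)O[C@@H]2C[C@@H](CO)C(=O)C[C@H]3O[C@@]3(C)C[C@@H](OC(=O)[C@H](C)CC)[C@@H]12 | target

**Total step count:** 10. **Longest linear sequence:** 9 (steps 2–10 from nerol, or steps 1 and 3–10 from 1).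

**Steps most likely to fail, most likely first**

Step 9 (ring closure). The allylchromium from 19 carries the C8 carboxylate in a vinylogous β‑position and may lose it to give a diene (1,4‑elimination) faster than the ten‑membered ring forms; oligomers or the 6,7‑cis lactone are the other threats. The fallback puts the ester on after ring closure and sets out from 15. LiBr opens 15 and the alkoxide is silylated (TBSOTf, 2,6‑lutidine) to give the C8 tert‑butyldimethylsilyl ether allyl bromide F1. Dilute HCl/THF gives the lactol diol with C8–OTBS, F2. CrCl2 under the step 9 conditions closes it to the C8–OTBS macrolactone diol F3; a silyloxy group is not a leaving group. 2,2‑Dimethoxypropane/PPTS gives the 3,15‑acetonide F4, buffered HF·pyridine gives the free C8 alcohol acetonide F5, and DCC/DMAP with 16 gives the ester acetonide F6. Aqueous acetic acid removes the acetonide and the route is rejoined at 21.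

Step 10 (epoxide face and alcohol selectivity). If the dioxirane attacks the α‑face, the epoxide is made by the face‑inverting halohydrin route, setting out from 21. NBS in aqueous THF forms the bromonium ion on the same exposed face and water opens it at tertiary C10 from the β‑side, giving the 1α‑bromo‑10β‑hydroxy bromohydrin F7. Ag2O closes it with inversion at C1 to the β‑epoxide, which rejoins the route at 22; the C3 alcohol is then oxidised with DMDO as in step 10.

Step 3 (allylbarium addition to an epimerisable aldehyde). If the addition is low‑yielding or erodes C4, the C2–C3 bond is made with a sulfone‑stabilised carbanion, setting out from 6 and 4. PhSO2Na in DMF converts 6 into neryl phenyl sulfone F8. n‑BuLi at −78 °C and then 4 give the β‑hydroxy sulfone F9, Dess–Martin periodinane gives the β‑keto sulfone F10, and SmI2 in THF/MeOH at −78 °C gives the ketone F11. NaBH4 gives the alcohol F12, and Et3SiCl/imidazole returns to the route at 9.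

**Further compounds**
F1 | step 9 | methyl (2Z,4R,6Z)-2-(bromomethyl)-4-[(tert-butyldimethylsilyl)oxy]-9-[(3S)-5-methoxyoxolan-3-yl]-6-methyl-9-[(triethylsilyl)oxy]nona-2,6-dienoate | BrC/C(C(=O)OC)=C\[C@H](O[Si](C)(C)C(C)(C)C)C/C(C)=C\CC(O[Si](CC)(CC)CC)[C@@H]1COC(OC)C1
F2 | step 9 | methyl (2Z,4R,6Z)-2-(bromomethyl)-4-[(tert-butyldimethylsilyl)oxy]-9-hydroxy-9-[(3S)-5-hydroxyoxolan-3-yl]-6-methylnona-2,6-dienoate | BrC/C(C(=O)OC)=C\[C@H](O[Si](C)(C)C(C)(C)C)C/C(C)=C\CC(O)[C@@H]1COC(O)C1
F3 | step 9 | (4S,6R,7S,8R)-8-[(tert-butyldimethylsilyl)oxy]-3,15-dihydroxygermacra-1(10)Z,11(13)-dien-12,6-olide | C=C1C(=O)O[C@@H]2C[C@@H](CO)C(O)C/C=C(C)\C[C@@H](O[Si](C)(C)C(C)(C)C)[C@@H]12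
F4 | step 9 | 3,15-O-isopropylidene acetal of F3 | C=C1C(=O)O[C@@H]2C[C@H]3COC(C)(C)OC3C/C=C(C)\C[C@@H](O[Si](C)(C)C(C)(C)C)[C@@H]12
F5 | step 9 | (4S,6R,7R,8R)-8-hydroxy-3,15-(isopropylidenedioxy)germacra-1(10)Z,11(13)-dien-12,6-olide | C=C1C(=O)O[C@@H]2C[C@H]3COC(C)(C)OC3C/C=C(C)\C[C@@H](O)[C@@H]12
F6 | step 9 | (4S,6R,7S,8R)-3,15-(isopropylidenedioxy)-8-[(2R)-2-methylbutanoyloxy]germacra-1(10)Z,11(13)-dien-12,6-olide | C=C1C(=O)O[C@@H]2C[C@H]3COC(C)(C)OC3C/C=C(C)\C[C@@H](OC(=O)[C@H](C)CC)[C@@H]12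
F7 | step 10 | 1α-bromo-3,10β,15-trihydroxy-8-[(2R)-2-methylbutanoyloxy]germacr-11(13)-en-12,6-olide | C=C1C(=O)O[C@@H]2C[C@@H](CO)C(O)C[C@H](Br)[C@@](C)(O)C[C@@H](OC(=O)[C@H](C)CC)[C@@H]12
F8 | step 3 | neryl phenyl sulfone | CC(C)=CCC/C(C)=C\CS(=O)(=O)c1ccccc1
F9 | step 3 | (3Z)-1-[(3S)-5-methoxyoxolan-3-yl]-4,8-dimethyl-2-(phenylsulfonyl)nona-3,7-dien-1-ol | CC(C)=CCC/C(C)=C\C(C(O)[C@@H]1COC(OC)C1)S(=O)(=O)c1ccccc1
F10 | step 3 | (3Z)-1-[(3S)-5-methoxyoxolan-3-yl]-4,8-dimethyl-2-(phenylsulfonyl)nona-3,7-dien-1-one | CC(C)=CCC/C(C)=C\C(C(=O)[C@@H]1COC(OC)C1)S(=O)(=O)c1ccccc1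
F11 | step 3 | (3Z)-1-[(3S)-5-methoxyoxolan-3-yl]-4,8-dimethylnona-3,7-dien-1-one | CC(C)=CCC/C(C)=C\CC(=O)[C@@H]1COC(OC)C1
F12 | step 3 | (3Z)-1-[(3S)-5-methoxyoxolan-3-yl]-4,8-dimethylnona-3,7-dien-1-ol | CC(C)=CCC/C(C)=C\CC(O)[C@@H]1COC(OC)C1
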